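The whole α-methylene-γ-butyrolactone ring (O, C12, C11, C7, C6) is taken off in one cut. The lactone oxygen sits on C6, allylic to the Z-C4=C5 alkene of the ten-membered ring. C6 and C7 are therefore read as the E-alkene end of a ring-embedded (4Z,6E)-1,3-diene. In the last step a palladium-catalysed heteroannulation with 2-bromoacrylic acid adds C11 to C7 and the carboxylate oxygen to C6 on the outer ring face. This closes the trans-fused lactone, sets both stereocentres and leaves C4=C5 in place. The precursor is the lactone-free epoxy dienol isovalerate, closed by a Nozaki–Hiyama–Kishi reaction.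

Key step: step 13

Numbering remark: germacranolide numbers are used. C1–C10 are the ring carbons (C1/C10 epoxide, C3 carbinol, C4=C5, C6 lactone O–CH, C7, C8 ester carbinol). C11–C13 are the acrylate unit, C14 is the methyl on C10 and C15 the methyl on C4.
Assumption: the sense of induction of (R)-TRIP in step 4 is taken by analogy with aromatic and α,β-unsaturated aldehydes; should it be opposite for acrolein, the antipode of the acid is used.

Step 1
Reactants: 1 2-butyn-1-ol
Product: 3 (Z)-3-iodobut-2-en-1-ol, via cyclic alkenylalanate 2 (not isolated)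
Conditions: NaAlH2(OCH2CH2OCH3)2, THF, 0 °C to rt; then I2, THF, −78 °C to 0 °C; then H2O
Reagents that add atoms: iodine, II
Why: Hydroxyl-directed trans-hydroalumination of the propargylic alcohol places aluminium on the methyl-bearing carbon inside a five-membered alanate, and iodinolysis with retention gives the Z-iodide, which fixes the later C4=C5 geometry (iodine cis to the future C6).

Step 2
Reactants: 3 (Z)-3-iodobut-2-en-1-ol
Product: 4 (Z)-3-iodobut-2-enal
Conditions: activated MnO2, CH2Cl2, rt, dark
Reagents that add atoms: none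
Why: Allylic alcohol oxidation on MnO2 is neutral and heterogeneous, so the Z-enal should form without isomerisation.

Step 3
Reactants: 4 (Z)-3-iodobut-2-enal
Product: 5 (3Z)-4-iodopenta-1,3-diene
Conditions: CH3PPh3Br, KN(SiMe3)2, THF, −78 °C to 0 °C; product kept as a cold solution in the dark
Reagents that add atoms: methyltriphenylphosphonium bromide, C[P+](c1ccccc1)(c1ccccc1)c1ccccc1.[Br-]
Why: Wittig methylenation with the non-stabilised ylide converts the aldehyde into the terminal vinyl group (future C6) at low temperature without touching the alkenyl iodide.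

Step 4
Reactants: 6 acrolein; 7 allenylboronic acid pinacol ester
Product: 9 (R)-hex-1-en-5-yn-3-ol, via pinacol borate ester 8 (not isolated)
Conditions: (R)-TRIP (10 mol %), 4 Å MS, toluene, −20 °C; then H2O
Reagents that add atoms: none
Why: In this chiral phosphoric acid-catalysed propargylation the allenylboronate reacts through a closed six-membered SE2' transition state hydrogen-bonded to (R)-TRIP, which should direct attack to the Re face of acrolein and set C8 as R.

Step 5
Reactants: 9 (R)-hex-1-en-5-yn-3-ol; 10 ethylene oxide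
Product: 13 (3R,5E)-5-methylocta-1,5-diene-3,8-diol, via alkenyldimethylalane 11 (not isolated), via lithium alkenylalanate 12 (not isolated)
Conditions: Me3Al (3 equiv), Cp2ZrCl2 (0.25 equiv), CH2Cl2, 0 °C to rt; volatiles removed; n-BuLi, hexane/THF, −78 °C; 10, −78 °C to 0 °C; then H2O
Reagents that add atoms: trimethylaluminium, C[Al](C)C
Why: Negishi zirconium-catalysed syn-carboalumination of the terminal alkyne (hydroxyl masked in situ as its dimethylaluminium alkoxide) puts methyl on C10 and aluminium on C1, and the derived alanate opens ethylene oxide with retention to give the E-C1=C10 alkene carrying C2 and C3.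

Step 6
Reactants: 13 (3R,5E)-5-methylocta-1,5-diene-3,8-diol
Product: 14 (3R,5E)-8-(tert-butyldimethylsilyloxy)-5-methylocta-1,5-dien-3-ol
Conditions: TBSCl (1.05 equiv), imidazole, CH2Cl2, 0 °C
Reagents that add atoms: tert-butyldimethylsilyl chloride, CC(C)(C)[Si](C)(C)Cl
Why: The unhindered primary C3 hydroxyl is silylated faster than the secondary allylic C8 hydroxyl (steric chemoselectivity of TBSCl).

Step 7
Reactants: 14 (3R,5E)-8-(tert-butyldimethylsilyloxy)-5-methylocta-1,5-dien-3-ol; 15 isovaleryl chloride
Product: 16 (3R,5E)-8-(tert-butyldimethylsilyloxy)-5-methylocta-1,5-dien-3-yl 3-methylbutanoate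
Conditions: pyridine, DMAP (cat.), CH2Cl2, 0 °C to rt
Reagents that add atoms: none
Why: DMAP-catalysed acylation installs the isovalerate of the target with retention at C8, so this oxygen never needs a protecting group.

Step 8
Reactants: 16 (3R,5E)-8-(tert-butyldimethylsilyloxy)-5-methylocta-1,5-dien-3-yl 3-methylbutanoate
Product: 17 (2R)-1-[(2R,3R)-3-(2-(tert-butyldimethylsilyloxy)ethyl)-2-methyloxiran-2-yl]but-3-en-2-yl 3-methylbutanoate
Conditions: D-fructose-derived Shi ketone (0.3 equiv), Oxone (2KHSO5·KHSO4·K2SO4), K2CO3, Na2B4O7 buffer, Bu4NHSO4, MeCN/CH2(OMe)2/H2O, 0 °C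
Reagents that add atoms: potassium peroxymonosulfate, [K+].[O-]S(=O)(=O)OO
Why: In the Shi asymmetric epoxidation the dioxirane of the D-fructose-derived ketone attacks the electron-rich E-trisubstituted alkene through the spiro transition state that gives R,R-epoxides from E-alkenes, which sets C1 and C10 under reagent control and leaves the monosubstituted allylic-ester alkene alone.

Step 9
Reactants: 17 (2R)-1-[(2R,3R)-3-(2-(tert-butyldimethylsilyloxy)ethyl)-2-methyloxiran-2-yl]but-3-en-2-yl 3-methylbutanoate; 5 (3Z)-4-iodopenta-1,3-diene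
Product: 18 (2R,3E,5Z)-1-[(2R,3R)-3-(2-(tert-butyldimethylsilyloxy)ethyl)-2-methyloxiran-2-yl]-6-iodohepta-3,5-dien-2-yl 3-methylbutanoate
Conditions: 5 (3 equiv), second-generation Hoveyda–Grubbs catalyst (10 mol %), CH2Cl2, 40 °C
Reagents that add atoms: none
Why: In this ene–diene cross-metathesis only the two monosubstituted alkenes are accessible to ruthenium (the iodine-bearing trisubstituted C4=C5 bond is inert), and the conjugated product should form as the favoured 6E isomer with the Z-iodide untouched.

Step 10
Reactants: 18 (2R,3E,5Z)-1-[(2R,3R)-3-(2-(tert-butyldimethylsilyloxy)ethyl)-2-methyloxiran-2-yl]-6-iodohepta-3,5-dien-2-yl 3-methylbutanoate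
Product: 19 (2R,3E,5Z)-1-[(2R,3R)-3-(2-hydroxyethyl)-2-methyloxiran-2-yl]-6-iodohepta-3,5-dien-2-yl 3-methylbutanoate
Conditions: Bu4NF, AcOH (1:1), THF, 0 °C to rt
Reagents that add atoms: none
Why: Fluoride cleaves the primary silyl ether, and buffering with acetic acid keeps the ester and the epoxide safe from alkoxide-induced migration or opening.

Step 11
Reactants: 19 (2R,3E,5Z)-1-[(2R,3R)-3-(2-hydroxyethyl)-2-methyloxiran-2-yl]-6-iodohepta-3,5-dien-2-yl 3-methylbutanoate
Product: 20 (2R,3E,5Z)-6-iodo-1-[(2R,3R)-2-methyl-3-(2-oxoethyl)oxiran-2-yl]hepta-3,5-dien-2-yl 3-methylbutanoate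
Conditions: Dess–Martin periodinane, NaHCO3, CH2Cl2, 0 °C; used at once
Reagents that add atoms: none
Why: Dess–Martin oxidation with bicarbonate buffering gives the β,γ-epoxy aldehyde under neutral conditions, which avoids base-induced opening to the γ-hydroxy enal.

Step 12
Reactants: 20 (2R,3E,5Z)-6-iodo-1-[(2R,3R)-2-methyl-3-(2-oxoethyl)oxiran-2-yl]hepta-3,5-dien-2-yl 3-methylbutanoate
Product: 22 (1R,3R,4Z,6E,8R,10R)-3-hydroxy-4,10-dimethyl-11-oxabicyclo[8.1.0]undeca-4,6-dien-8-yl 3-methylbutanoate, via alkenylchromium dichloride 21 (not isolated)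
Conditions: CrCl2 (10 equiv), NiCl2 (0.1 equiv), DMSO, rt, slow addition of 20 to 2 mM final concentration; then H2O
Reagents that add atoms: none
Why: In this Nozaki–Hiyama–Kishi macrocyclisation nickel-catalysed insertion into the C4–I bond and transmetalation give alkenylchromium 21 with retention of the Z geometry, it adds only to the aldehyde under high dilution, and in the staggered crown-like transition state the chromium-bound oxygen stands perpendicular to the C4=C5 plane while H3 eclipses the C15 methyl (least A1,2 strain), which exposes the Si face and should set C3 as R.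

Step 13
Reactants: 22 (1R,3R,4Z,6E,8R,10R)-3-hydroxy-4,10-dimethyl-11-oxabicyclo[8.1.0]undeca-4,6-dien-8-yl 3-methylbutanoate; 23 2-bromoacrylic acid
Product: 25 (1R,3R,4Z,6R,7R,8R,10R)-1,10-epoxy-3-hydroxy-8-(3-methylbutanoyloxy)germacra-4,11(13)-dien-12,6-olide (CNP0300193.1), via oxapalladacycle 24 (not isolated)
Conditions: Pd2(dba)3 (5 mol %), Ag2CO3 (1.5 equiv), 23 (3 equiv, slow addition), DMF, 45 °C, dark
Reagents that add atoms: none
Why: Zerovalent palladium inserts into the C–Br bond of the 2-bromoacrylate, Ag2CO3 strips bromide, and the cationic alkenylpalladium adds syn across the E-C6=C7 end of the diene (C11 to C7, Pd to C6) to give an η3-allyl over C4–C6 that the pendant carboxylate chelates as oxapalladacycle 24, from which C–O reductive elimination at C6 releases 25 and zerovalent palladium. The closest known reaction type is the Larock heteroannulation of 1,3-dienes by organic halides that carry a carboxylic acid, phenol or amine. The one ring closed is the five-membered lactone, formed by inner-sphere ring contraction of the six-membered palladacycle (formally a 5-exo attack of oxygen on allyl terminus C6), whereas closure at C4 would need a seven-membered ring at a quaternary carbon. C7 is controlled by the ring: in the crown conformer fixed by the trans-1,10-epoxide (chair-like C6=C7–C8–C9–C10–C1 segment, planar s-trans diene) only the outer face of the E-alkene is open, and that face gives 7R; C6 follows from C7 because the ring blocks the inner face, so both bonds form on the same face and syn addition to an E-alkene gives the trans-fused 6R,7R lactone. The step needs regioselectivity (secured by the CH terminus C7 against the fully substituted C4), retention of the Z-C4=C5 geometry (syn/anti exchange would need a tertiary η1-palladium at C4) and chemoselectivity (a phosphine-free, halide-free cationic catalyst prefers the electron-rich diene to the acrylate C=C bonds and should not ionise the allylic C8 ester, the C3 carbinol or the product lactone, and the 1,10-epoxide is not allylic).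

Compound list
1 | 2-butyn-1-ol | CC#CCO | starting material
2 | sodium cyclic alkenylalanate (five-membered O–Al–C ring, two 2-methoxyethoxy groups on aluminium) | [Na+].CC1=CCO[Al-]1(OCCOC)OCCOC | intermediate
3 | (Z)-3-iodobut-2-en-1-ol | C/C(I)=C/CO | intermediate
4 | (Z)-3-iodobut-2-enal | C/C(I)=C/C=O | intermediate
5 | (3Z)-4-iodopenta-1,3-diene | C/C(I)=C/C=C | intermediate
6 | acrolein | C=CC=O | starting material
7 | allenylboronic acid pinacol ester | C=C=CB1OC(C)(C)C(C)(C)O1 | starting material
8 | (R)-hex-1-en-5-yn-3-yl pinacol borate | CC1(C)OB(O[C@@H](C=C)CC#C)OC1(C)C | intermediate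
9 | (R)-hex-1-en-5-yn-3-ol | O[C@@H](C=C)CC#C | intermediate
10 | ethylene oxide | C1CO1 | starting material
11 | (E)-alkenyldimethylalane of 9, hydroxyl as dimethylaluminium alkoxide | C[Al](C)O[C@@H](C=C)C/C(C)=C/[Al](C)C | intermediate
12 | lithium butyl(dimethyl)alkenylalanate derived from 11 | C[Al](C)O[C@@H](C=C)C/C(C)=C/[Al-](C)(C)CCCC.[Li+] | intermediate
13 | (3R,5E)-5-methylocta-1,5-diene-3,8-diol | O[C@@H](C=C)C/C(C)=C/CCO | intermediate
14 | (3R,5E)-8-(tert-butyldimethylsilyloxy)-5-methylocta-1,5-dien-3-ol | O[C@@H](C=C)C/C(C)=C/CCO[Si](C)(C)C(C)(C)C | intermediate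
15 | isovaleryl chloride | CC(C)CC(=O)Cl | starting material
16 | (3R,5E)-8-(tert-butyldimethylsilyloxy)-5-methylocta-1,5-dien-3-yl 3-methylbutanoate | CC(C)CC(=O)O[C@@H](C=C)C/C(C)=C/CCO[Si](C)(C)C(C)(C)C | intermediate
17 | (2R)-1-[(2R,3R)-3-(2-(tert-butyldimethylsilyloxy)ethyl)-2-methyloxiran-2-yl]but-3-en-2-yl 3-methylbutanoate | CC(C)CC(=O)O[C@@H](C=C)C[C@@]1(C)O[C@@H]1CCO[Si](C)(C)C(C)(C)C | intermediate
18 | (2R,3E,5Z)-1-[(2R,3R)-3-(2-(tert-butyldimethylsilyloxy)ethyl)-2-methyloxiran-2-yl]-6-iodohepta-3,5-dien-2-yl 3-methylbutanoate | CC(C)CC(=O)O[C@@H](/C=C/C=C(/C)I)C[C@@]1(C)O[C@@H]1CCO[Si](C)(C)C(C)(C)C | intermediate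
19 | (2R,3E,5Z)-1-[(2R,3R)-3-(2-hydroxyethyl)-2-methyloxiran-2-yl]-6-iodohepta-3,5-dien-2-yl 3-methylbutanoate | CC(C)CC(=O)O[C@@H](/C=C/C=C(/C)I)C[C@@]1(C)O[C@@H]1CCO | intermediate
20 | (2R,3E,5Z)-6-iodo-1-[(2R,3R)-2-methyl-3-(2-oxoethyl)oxiran-2-yl]hepta-3,5-dien-2-yl 3-methylbutanoate | CC(C)CC(=O)O[C@@H](/C=C/C=C(/C)I)C[C@@]1(C)O[C@@H]1CC=O | intermediate
21 | alkenylchromium dichloride derived from 20 (CrCl2 in place of iodine, Z retained) | CC(C)CC(=O)O[C@@H](/C=C/C=C(/C)[Cr](Cl)Cl)C[C@@]1(C)O[C@@H]1CC=O | intermediate
22 | (1R,3R,4Z,6E,8R,10R)-3-hydroxy-4,10-dimethyl-11-oxabicyclo[8.1.0]undeca-4,6-dien-8-yl 3-methylbutanoate | CC(C)CC(=O)O[C@H]1/C=C/C=C(/C)[C@H](O)C[C@H]2O[C@]2(C)C1 | intermediate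
23 | 2-bromoacrylic acid | C=C(Br)C(=O)O | starting material
24 | six-membered oxapalladacycle (σ form of the η3-allylpalladium carboxylate; Pd on C6, C11 on C7) | C=C1C(=O)O[Pd][C@@H]2/C=C(/C)[C@H](O)C[C@H]3O[C@]3(C)C[C@@H](OC(=O)CC(C)C)[C@@H]12 | intermediate
25 | (1R,3R,4Z,6R,7R,8R,10R)-1,10-epoxy-3-hydroxy-8-(3-methylbutanoyloxy)germacra-4,11(13)-dien-12,6-olide (CNP0300193.1) | C=C1C(=O)O[C@@H]2/C=C(/C)[C@H](O)C[C@H]3O[C@]3(C)C[C@@H](OC(=O)CC(C)C)[C@@H]12 | target

Total step count: 13. Longest linear sequence: 10 steps (steps 4 to 13, from acrolein).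

Steps most likely to fail

1. Step 13.
- What may go wrong: carbopalladation of the hindered internal diene may be slow. Heck reaction may compete at the acrylate C=C bonds of 23 or 25. Allylic C–O bonds may ionise, silver carbonate may oxidise the C3 carbinol, or a flipped ring conformer may be attacked and give the wrong face.
- Fallback: it sets out from 22 and uses a radical–polar crossover carbolactonisation. Mn(OAc)3·2H2O and malonic acid (KOAc, AcOH/MeCN, 23 °C) add the malonyl radical to C7. Trivalent manganese oxidises the allyl radical to the cation, and a carboxyl group closes on C6 to give the α-carboxy lactone F1 (C11 epimers). Decarboxylative Mannich methylenation (aqueous CH2O, Et2NH, NaOAc, AcOH) then comes back to the route at 25.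

2. Step 12.
- What may go wrong: facial selectivity at the aldehyde may be poor during ring closure. Ten-membered ring closure may be slow against oligomerisation, and the epoxide may erode through iodide and Lewis-acidic chromium salts.
- Fallback: it sets out from 20 and moves the control of C3 from the C–C bond formation to a reagent-controlled reduction. The closure is run without regard to C3. The 3S alcohol F2 is oxidised together with any 22 (MnO2, CH2Cl2) to the macrocyclic dienone F3. Corey–Bakshi–Shibata reduction ((S)-2-methyl-CBS-oxazaborolidine, BH3·SMe2, THF, −30 °C) treats the alkenyl side as the large group and comes back to the route at 22.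

3. Step 9.
- What may go wrong: the vinylcarbene formed from the iododiene may turn over sluggishly, 5 may homodimerise, or the E selectivity may be incomplete.
- Fallback: it sets out from 17 and 3 and replaces metathesis by carbonyl olefination.
 - Ozonolysis of the vinyl group of 17 (O3, CH2Cl2, −78 °C; Me2S) gives the α-acyloxy aldehyde F4.
 - In parallel 3 is converted (CBr4, PPh3) into (Z)-1-bromo-3-iodobut-2-ene F5 and, by Arbuzov reaction with P(OEt)3, into diethyl (Z)-(3-iodobut-2-enyl)phosphonate F6.
 - Horner–Wadsworth–Emmons olefination of F4 with F6 (LiN(SiMe3)2, THF, −78 °C) comes back to the route at 18.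

Further compounds
F1 | step 13 | α-carboxy lactone (11-carboxy-11,13-dihydro-13-nor analogue of 25, C11 epimers) | OC(=O)C1C(=O)O[C@@H]2/C=C(/C)[C@H](O)C[C@H]3O[C@]3(C)C[C@@H](OC(=O)CC(C)C)[C@@H]12
F2 | step 12 | (1R,3S,4Z,6E,8R,10R)-3-hydroxy-4,10-dimethyl-11-oxabicyclo[8.1.0]undeca-4,6-dien-8-yl 3-methylbutanoate | CC(C)CC(=O)O[C@H]1/C=C/C=C(/C)[C@@H](O)C[C@H]2O[C@]2(C)C1
F3 | step 12 | (1R,4Z,6E,8R,10R)-4,10-dimethyl-3-oxo-11-oxabicyclo[8.1.0]undeca-4,6-dien-8-yl 3-methylbutanoate | CC(C)CC(=O)O[C@H]1/C=C/C=C(/C)C(=O)C[C@H]2O[C@]2(C)C1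
F4 | step 9 | (2R)-1-[(2R,3R)-3-(2-(tert-butyldimethylsilyloxy)ethyl)-2-methyloxiran-2-yl]-3-oxopropan-2-yl 3-methylbutanoate | CC(C)CC(=O)O[C@@H](C=O)C[C@@]1(C)O[C@@H]1CCO[Si](C)(C)C(C)(C)C
F5 | step 9 | (Z)-1-bromo-3-iodobut-2-ene | C/C(I)=C/CBr
F6 | step 9 | diethyl (Z)-(3-iodobut-2-enyl)phosphonate | C/C(I)=C/CP(=O)(OCC)OCC
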